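After 50.0 s the south-west flask reads X at 44.8 % and Z at 49.8 %, and the fall of X has slowed. You want the same pair from two flasks with twice the concentration of everything.

common to all: J 0.1 mol%
- south-west: X 5.5 mM; Z 5.5 mM; G 1.2 equiv; run made earlier
- Wednesday's: X 11 mM; Z 11 mM; G 1.20 equiv; time 3.0 min
- Friday's: X 11 mM; Z 11 mM; G 1.20 equiv; time 1.0 min

- south-west (time / s: Z / %, X / %, D / %): 10.0: 50.1, 48.1, 1.7; 20.0: 49.7, 46.8, 2.4; 30.0: 49.9, 45.4, 3.3; 40.0: 50.0, 44.9, 3.6; 50.0: 49.8, 44.8, 4.2

(readings scatter by 0.3 percentage points)

- J is single-handed; X and Z are mirror images of each other, charged as a racemate, each of them at the stated concentration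
- the analysis behind the earlier runs scatters by 0.3 percentage points, standard deviation
- an excess is the difference of the two amounts in percent of their sum
- an excess is below zero if the other one leads
- no earlier run changes the charge of J; that part of a forecast is a guess

1. which of the two ends with the higher excess of Z over X among what is left of the two ("neither" if they lie within 2 percentage points) (Wednesday's / Friday's / neither)
2. excess of Z over X among what is left of the two at the end, Wednesday's
3. excess of Z over X among what is left of the two at the end, Friday's

Let the left fraction be what remains of X's charge. In the south-west flask, the logarithm of charge over left fraction is 0.110. Call this the exposure: X's mean pseudo-first-order rate constant times the time. Take Z as unchanged. The excess is then one minus the left fraction, over one plus it.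

Now suppose that rate constant goes with J times G. This is a guess for both, since no earlier run changes either. Both stand at twice their south-west level, so the exposure grows 4.00-fold to 0.439. By this reckoning 64.5 % of X's charge is left at 50.0 s.

The weak link is the stop at the last reading. Between 30.0 s and 50.0 s X still fell by 0.6 percentage points, against a scatter of 0.3 points per reading. Read from these scattered readings, that is a mean tail of 0.0399 min⁻¹. Scaled the same way and run to each end, it lifts Friday's exposure to 0.466 and Wednesday's to 0.785. So I commit to 22.9 % for Friday's and 37.4 % for Wednesday's, with Wednesday's ahead.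

The forecast differs. It says neither, with 11 % for Wednesday's (range 5.5 % to 14 %) and 10.3 % for Friday's. Its ground: “the stall suggests J is dying”.

The flasks give 32.3 % for Wednesday's and 19.6 % for Friday's, and the higher excess is in Wednesday's.

    G ⇌ Q (K = 1.10, k = 0.0220 s⁻¹)
    2 G → L (k = 0.943 M⁻¹ s⁻¹)
    G + J + X → J + D (k = 1.22 × 10⁵ M⁻² s⁻¹)
    D ⇌ E (k = 0.0223 s⁻¹)
    G + J + Z → J + E (k = 2860 M⁻² s⁻¹)

Friday's left fraction of 67 % is an exposure of 0.406, against my 0.466. Wednesday's 50 % is 0.686, against my 0.785. Scaled by J to the neighbour of Friday's with 0.04 mol%, Friday's exposure leaves 85.0 % of X's charge, and that flask holds 83 % of it. In Friday's first 0.500 min, G fell to 30.1 % of its charge while G, J and X made D, and Q reached 3.29 mM. Between 1.50 min and 3.00 min on Wednesday's, with J at 100 %, Q sank from 2.87 mM to 1.86 mM while X, in percent of the pair charged, still went from 30.5 % to 25.2 %.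

(The earlier runs and the new flask were computed from invented constants, noise included.)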